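Saturday's run and Friday's run share their coupling partner and free catalyst, but their substrate charges differ by a factor of 20.9; they are the evidence for the six new flasks.

| setting | Saturday's | Friday's | gamma | delta | epsilon | beta | zeta | theta |
|---|---|---|---|---|---|---|---|---|
| substrate | 0.023 M | 0.48 M | 0.025 M | 0.040 M | 0.15 M | 0.073 M | 0.020 M | 0.30 M |
| coupling partner | 0.0876 M | 0.0876 M | 0.0876 M | 0.0876 M | 0.0876 M | 0.0876 M | 0.0876 M | 0.0876 M |
| free catalyst | 0.36 mM | 0.36 mM | 0.36 mM | 0.36 mM | 0.36 mM | 0.36 mM | 0.36 mM | 0.36 mM |
| remark | run made earlier | run made earlier |  |  |  |  |  |  |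
| time |  |  | 3.0 min | 3.0 min | 3.0 min | 3.0 min | 3.0 min | 3.0 min |

| run | time / min | target / % |
|---|---|---|
| Saturday's | 0.167 | 1 |
| Saturday's | 0.500 | 8 |
| Saturday's | 0.833 | 13 |
| Saturday's | 1.33 | 19 |
| Saturday's | 2.00 | 29 |
| Saturday's | 2.50 | 33 |
| Saturday's | 3.00 | 37 |
| Friday's | 0.417 | 3 |
| Friday's | 0.833 | 3 |
| Friday's | 1.33 | 1 |
| Friday's | 1.50 | 1 |
| Friday's | 2.00 | 1 |
| Friday's | 2.50 | 4 |
| Friday's | 3.00 | 4 |

(readings scatter by 1.5 percentage points)

- ranking by amount of target, in percent of the substrate charged, from high to low, at 3.0 min (gamma / delta / epsilon / beta / zeta / theta)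
- the same order at 25 min (gamma / delta / epsilon / beta / zeta / theta)
- the amount of target, in percent of the substrate charged of the flask you put first, at 3.0 min
- the amount of target, in percent of the substrate charged of the flask you put last, at 3.0 min

- a species is counted by the substrate in it: one idle adduct counts as two
- amounts and yields of target count idle adduct too
- the numbers in the tables scatter by 1.5 percentage points (one standard deviation)
- steps that have been proposed: coupling partner + free catalyst <-> catalyst intermediate A; substrate + catalyst intermediate B -> catalyst intermediate C; 2 free catalyst -> spent catalyst; catalyst intermediate C -> free catalyst + target; substrate + target <-> idle adduct; catalyst intermediate A <-> by-product + catalyst intermediate B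
- in an amount of target, one idle adduct counts as one target

On Saturday substrate is the limiting reagent, with a smaller charge than the coupling partner, and its ledger closes at 3.00 min as follows: 37% is read as target, catalyst intermediate C can hold 1.57% of the charge, and the remaining 61.4% or more is unreacted substrate, free or paired in idle adduct. That entry for target is a mean rate of 0.00284 M min⁻¹. Friday's last reading, 4% with a scatter of 1.5 percentage points, gives 0.00640 M min⁻¹.

Take rate = V s/(K + s), with V a ceiling, K the substrate level of half rate, and s the mean substrate, meaning the charge less half of what reacted: 0.0187 M on Saturday and 0.470 M on Friday. Using Friday's rate as the ceiling gives K = 0.0235 M. Putting that back raises the ceiling to 0.00672 M min⁻¹ and K to 0.0257 M. Divided by the catalyst charged, the ceiling becomes 18.7 min⁻¹, the ceiling turnover frequency: target made per charged catalyst per minute at high substrate.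

This reckoning, my own, runs the same ledger for zeta, where substrate is again the limiting reagent, with a smaller charge than the coupling partner. Full charge as s gives 44.2%, the depleted mean gives 38.1%, and one more round gives 39.0%. For theta the first round gives 6.19%. In this rate law, at a fixed ceiling and time, the percentage falls as the charge rises, so zeta, with a smaller charge than any other flask, leads, and theta, with a larger one than any other, trails.

The forecast says zeta > gamma > delta > beta > epsilon > theta at 3.0 min and zeta > gamma > delta > beta > epsilon > theta at 25 min, with 40% (36% to 45%) for its first flask and 5.7% (3.5% to 8%) for its last. Its ground is that “a twentyfold rise in substrate only doubles the rate, which means saturation”. My zeta stands lower than its figure, and my first-round theta higher.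

The flasks give zeta > gamma > delta > beta > epsilon > theta at 3.0 min and zeta > gamma > delta > beta > epsilon > theta at 25 min, with zeta at 40.1% and theta at 4.86%, inside the forecast's ranges. Zeta's target count includes 11.9% inside idle adduct. Put back at zeta's mean substrate, the ceiling turnover gives 7.17 min⁻¹, against 7.42 min⁻¹ found. With the other amounts and the time held, zeta moves 5 points, out of the forecast's range, at 0.289 mM or 0.445 mM of free catalyst.

    coupling partner + free catalyst ⇌ catalyst intermediate A (K = 16.0 L mol⁻¹, k = 34.0 L mol⁻¹ s⁻¹)
    substrate + catalyst intermediate B → catalyst intermediate C (k = 32.0 L mol⁻¹ s⁻¹)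
    2 free catalyst → spent catalyst (k = 22.0 L mol⁻¹ s⁻¹)
    catalyst intermediate C → free catalyst + target (k = 2.80 s⁻¹)
    substrate + target ⇌ idle adduct, settled at all times (K = 44.0 L mol⁻¹)
    catalyst intermediate A ⇌ by-product + catalyst intermediate B (K = 0.0110 M, k = 0.690 s⁻¹)

In the neighbour flask, zeta with 6.1 × 10⁻⁴ M of free catalyst, the ceiling turnover frequency, taken as unchanged, gives a ceiling of 0.0114 M min⁻¹, and the rounds give 74.8%, 56.0%, 61.4%. The computed result is 52.5%, lower than reckoned, with spent catalyst at 31.9% of the catalyst charged against 20.9% in zeta.

(The data were generated by integration for substances that don't exist; scatter was added.)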